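**Retrosynthetic overview**
- The target is opened at the C5–O bond: a 2-methoxy-3-alkyl-1,4-benzoquinone receives its last ring oxygen by oxygen-atom transfer from an amine N-oxide, and the methyl ether is hydrolysed in the same pot.
- The methoxyquinone comes from 1,2,4-trimethoxy-3-alkylbenzene by oxidative demethylation with (NH4)2Ce(NO3)6.
- The C19 chain is cut between C10 and C11: an aryl-decyl bromide is joined to a B-alkyl-9-BBN made from (4E)-nona-1,4-diene (alkyl–alkyl Suzuki coupling).
- The aryl-decyl bromide comes from 1,2,4-trimethoxybenzene (lithiation at C3) and 1,10-dibromodecane; the diene comes from hex-1-yne (hydrozirconation sets E) and allyl bromide.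
- No ring is formed; the only ring is the purchased benzene ring, which is oxidised to the quinone.

Assumption: the target has no stereocentre, so "single enantiomer" is read as the single (14E) alkene isomer, its only stereochemical element.

**Step 1**
Reactants: 1 1,2,4-trimethoxybenzene; 2 1,10-dibromodecane
Product: 4 3-(10-bromodecyl)-1,2,4-trimethoxybenzene, via (2,3,6-trimethoxyphenyl)lithium 3 (not isolated)
Conditions: n-BuLi (1.05 equiv), THF, 0 °C to rt, 1 h; then add to 2 (4 equiv), THF, 0 °C to rt, 12 h
Reagents that add atoms: none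
Why: Directed ortho-metalation removes the C3 proton flanked by two methoxy groups and the aryllithium displaces one bromide of the excess dibromide in an SN2 alkylation, the excess suppressing double arylation; no stereo element is made.

**Step 2**
Reactants: 5 hex-1-yne; 6 allyl bromide
Product: 8 (4E)-nona-1,4-diene, via (E)-hex-1-enylzirconocene chloride 7 (not isolated)
Conditions: Cp2Zr(H)Cl (1.1 equiv), THF, rt, 1 h; then 6 (1.2 equiv), CuCl (10 mol%), 0 °C to rt, 3 h
Reagents that add atoms: none
Why: Schwartz hydrozirconation adds Zr–H syn and anti-Markovnikov across the terminal alkyne, which fixes the E geometry of the future C14=C15 alkene, and CuCl-catalysed allylation of the alkenylzirconocene forms the C–C bond with retention of that geometry.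

**Step 3**
Reactants: 8 (4E)-nona-1,4-diene; 4 3-(10-bromodecyl)-1,2,4-trimethoxybenzene
Product: 10 1,2,4-trimethoxy-3-[(14E)-nonadec-14-en-1-yl]benzene, via B-[(4E)-non-4-en-1-yl]-9-BBN 9 (not isolated)
Conditions: 8 (1.3 equiv), 9-BBN (1.3 equiv), THF, 0 °C to rt, 4 h; then 4, Pd(OAc)2 (4 mol%), PCy3 (8 mol%), K3PO4·H2O (1.3 equiv), THF, rt, 24 h
Reagents that add atoms: none
Why: 9-BBN hydroborates only the terminal alkene of the skipped diene (anti-Markovnikov) and the B-alkyl-9-BBN couples with the primary alkyl bromide in an alkyl–alkyl Suzuki–Miyaura reaction under a PCy3-ligated zerovalent palladium catalyst, leaving the E alkene untouched.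

**Step 4**
Reactants: 10 1,2,4-trimethoxy-3-[(14E)-nonadec-14-en-1-yl]benzene
Product: 11 2-methoxy-3-[(14E)-nonadec-14-en-1-yl]-1,4-benzoquinone
Conditions: (NH4)2Ce(NO3)6 (2.5 equiv), MeCN/H2O 2:1, 0 °C, 20 min
Reagents that add atoms: water (O)
Why: Oxidative demethylation of the para-dimethoxy pair by (NH4)2Ce(NO3)6 (water attacks the ipso carbons, methanol leaves) gives the p-quinone, while the third methoxy group survives as a vinylogous ester and the isolated alkene is inert at 0 °C.

**Step 5**
Reactants: 11 2-methoxy-3-[(14E)-nonadec-14-en-1-yl]-1,4-benzoquinone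
Product: 13 2,5-dihydroxy-3-[(14E)-nonadec-14-en-1-yl]-1,4-benzoquinone, via 5-hydroxy-2-methoxyquinone 12 (not isolated)
Conditions: Me3NO (anhydrous, 1.3 equiv), MeCN, Ar, 0 °C to rt; then 2 M aq NaOH, MeOH, 45 °C, 2 h; 1 M HCl to pH 2
Reagents that add atoms: trimethylamine N-oxide (C[N+](C)(C)[O-]); sodium hydroxide ([Na+].[OH-])
Why: Proposed new method: redox-neutral C–H hydroxylation of a quinone by oxygen-atom transfer from an amine N-oxide, in which the N-oxide oxygen adds in conjugate fashion to C5 (β to the C1 carbonyl, the only reactive enone terminus because the C4 carbonyl is deactivated as a vinylogous ester by the C2 methoxy group and C3 carries the chain), the resulting α-(trimethylammoniooxy) ketone loses trimethylamine by E1cB cleavage of the weak N–O bond with removal of the acidic C5–H, the 4,5-dione tautomerises to hydroxyquinone 12, and hydroxide then exchanges the C2 vinylogous methyl ester by addition–elimination; the closest known reactions are azide addition to quinones with internal redox loss of N2 to give aminoquinones, the Ganem/Kornblum oxidation of alkyl halides with amine N-oxides, and Weitz–Scheffer nucleophilic epoxidation.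

**Compound list**
1 | 1,2,4-trimethoxybenzene | COc1ccc(OC)c(OC)c1 | starting material
2 | 1,10-dibromodecane | BrCCCCCCCCCCBr | starting material
3 | (2,3,6-trimethoxyphenyl)lithium | COc1ccc(OC)c(OC)c1[Li] | intermediate
4 | 3-(10-bromodecyl)-1,2,4-trimethoxybenzene (chain between two methoxy groups) | COc1ccc(OC)c(OC)c1CCCCCCCCCCBr | intermediate
5 | hex-1-yne | CCCCC#C | starting material
6 | allyl bromide (3-bromoprop-1-ene) | C=CCBr | starting material
7 | chlorobis(cyclopentadienyl)[(E)-hex-1-en-1-yl]zirconium, Cp2Zr(Cl)(CH=CHBu) | CCCC/C=C/[Zr+2]Cl.c1cc[cH-]c1.c1cc[cH-]c1 | intermediate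
8 | (4E)-nona-1,4-diene | C=CC/C=C/CCCC | intermediate
9 | B-[(4E)-non-4-en-1-yl]-9-borabicyclo[3.3.1]nonane | CCCC/C=C/CCCB1C2CCCC1CCC2 | intermediate
10 | 1,2,4-trimethoxy-3-[(14E)-nonadec-14-en-1-yl]benzene | CCCC/C=C/CCCCCCCCCCCCCc1c(OC)ccc(OC)c1OC | intermediate
11 | 2-methoxy-3-[(14E)-nonadec-14-en-1-yl]cyclohexa-2,5-diene-1,4-dione | CCCC/C=C/CCCCCCCCCCCCCC1=C(OC)C(=O)C=CC1=O | intermediate
12 | 5-hydroxy-2-methoxy-3-[(14E)-nonadec-14-en-1-yl]cyclohexa-2,5-diene-1,4-dione | CCCC/C=C/CCCCCCCCCCCCCC1=C(OC)C(=O)C=C(O)C1=O | intermediate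
13 | 2,5-dihydroxy-3-[(14E)-nonadec-14-en-1-yl]cyclohexa-2,5-diene-1,4-dione | CCCC/C=C/CCCCCCCCCCCCCC1=C(O)C(=O)C=C(O)C1=O | target

**Totals**
Total step count: 5. Longest linear sequence: 4 (steps 1, 3, 4, 5; step 2 is a one-step side branch).

**Three steps most likely to fail**

Step 5 (proposed new oxygen transfer). The N-oxide may add too slowly to the deactivated methoxyquinone, or the adduct may close to the 5,6-epoxide instead of eliminating trimethylamine. The fallback uses known oxidative amination and hydrolysis. It sets out from 11: MeNH2 (33% in EtOH, excess) under air at rt replaces the C2 methoxy group and adds oxidatively at C5 to give 2,5-bis(methylamino)-3-[(14E)-nonadec-14-en-1-yl]-1,4-benzoquinone F1. Heating F1 in 2 M NaOH in EtOH/H2O and acidifying with HCl hydrolyses both vinylogous amides, and the route is rejoined at 13.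

Step 3 (alkyl–alkyl Suzuki coupling). β-Hydride elimination from the alkylpalladium intermediate or slow transmetalation may give low conversion. The fallback replaces the sp3–sp3 coupling by an sp3–sp2 B-alkyl Suzuki coupling. It sets out from 4: CH2=CHCH2MgBr with Li2CuCl4 (3 mol%) in THF at 0 °C gives 1,2,4-trimethoxy-3-(tridec-12-en-1-yl)benzene F2. Hydroboration of F2 with 9-BBN gives B-[13-(2,3,6-trimethoxyphenyl)tridecyl]-9-borabicyclo[3.3.1]nonane F3. In parallel, intermediate 7 is quenched with I2 to give (E)-1-iodohex-1-ene F4. Coupling of F3 with F4 using PdCl2(dppf) and K3PO4 in THF/DMF/H2O proceeds with retention of the E geometry and rejoins the route at 10.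

Step 4 (oxidative demethylation). The electron-rich arene has a free C5–H, so oxidative biaryl coupling or partial formation of the ortho-quinone can compete. The fallback sets out from 10: constant-current anodic oxidation at a Pt anode in 1% KOH/MeOH at 0 °C gives the quinone bis-ketal 1,3,3,6,6-pentamethoxy-2-[(14E)-nonadec-14-en-1-yl]cyclohexa-1,4-diene F5. Hydrolysis of F5 with 1 M aq HCl in acetone at rt rejoins the route at 11.

**Further compounds**
F1 | step 5 | 2,5-bis(methylamino)-3-[(14E)-nonadec-14-en-1-yl]-1,4-benzoquinone | CCCC/C=C/CCCCCCCCCCCCCC1=C(NC)C(=O)C=C(NC)C1=O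
F2 | step 3 | 1,2,4-trimethoxy-3-(tridec-12-en-1-yl)benzene | C=CCCCCCCCCCCCc1c(OC)ccc(OC)c1OC
F3 | step 3 | B-[13-(2,3,6-trimethoxyphenyl)tridecyl]-9-borabicyclo[3.3.1]nonane | COc1ccc(OC)c(OC)c1CCCCCCCCCCCCCB1C2CCCC1CCC2
F4 | step 3 | (E)-1-iodohex-1-ene | CCCC/C=C/I
F5 | step 4 | 1,3,3,6,6-pentamethoxy-2-[(14E)-nonadec-14-en-1-yl]cyclohexa-1,4-diene | CCCC/C=C/CCCCCCCCCCCCCC1=C(OC)C(OC)(OC)C=CC1(OC)OC
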